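(The data stem from a simulated flask with made-up constants; noise was put on by code.)

In a one-step world the solid substrate turns into target at a fixed fraction per minute, and a flask with twice the loading holds target in proportion. One chemist holds this view of the flasks below; a second holds another.

| flask | solid substrate | reagent | remark | time |
|---|---|---|---|---|
| red | 10 mM | 0.90 equiv | run made earlier |  |
| amber | 10 mM | 0.30 equiv | run made earlier |  |
| ash | 10 mM | 0.600 equiv |  | 15 min |
| maple | 20 mM | 0.600 equiv |  | 15 min |
| alder | 40 mM | 0.600 equiv |  | 15 min |

| run | time / min | target / % | solid substrate / % |
|---|---|---|---|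
| red | 0.417 | 1.0 | 95.1 |
| red | 0.833 | 0.9 | 91.0 |
| red | 1.33 | 1.0 | 87.3 |
| red | 1.50 | 1.0 | 84.8 |
| red | 2.00 | 2.6 | 81.2 |
| red | 2.50 | 2.9 | 76.3 |
| red | 3.00 | 4.1 | 73.2 |
| amber | 0.167 | 0.5 | 97.6 |
| amber | 0.500 | 1.0 | 94.7 |
| amber | 0.833 | 0 | 92.0 |
| amber | 1.33 | 2.3 | 86.7 |
| amber | 2.00 | 2.1 | 80.7 |
| amber | 2.50 | 3.1 | 77.7 |
| amber | 3.00 | 5.0 | 73.2 |

(scatter of a reading: 0.5 percentage points)

- solid substrate is a solid; its amount is given per volume of the solution
- at the start none of the solid substrate is in solution
- "hardly changes" means that all values lie within two and a half points (for a concentration: within two and a half percent of the largest)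

1. [target] at the end for ash, maple, alder, in this order
2. the shape of the row from first to last (hardly changes / rises all the way / falls all the way / rises, then falls / falls, then rises)

Both start from the same readings. At 3.00 min the solid substrate stands at 73.2 % in red and 73.2 % in amber, although amber has a third of red's reagent, so the reagent charge shows no effect on the loss of solid. Target is then 4.1 % and 5.0 %, so the solid dissolves first and target comes later.

The first chemist writes the loss as a fraction, k = 0.104 min⁻¹, and points to the bend: at 1.50 min red reads 84.8 %, below the 86.6 % of a straight line drawn to its reading at 3.00 min. The second answers that a solid dissolves towards a saturated solution, so its loss is counted per litre and slows as the solution fills. Red and amber share one loading, so their readings do not separate the two views.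

The second chemist reads 0.893 mM min⁻¹ from red over its first 3.00 min and calls it the dissolution flow F, the millimoles per litre that leave the solid each minute, whatever the loading. Turnovers follow as N = F·t/c, the charges of concentration c that this flow passes in time t: 1.34 in ash, 0.670 in maple, 0.335 in alder.

Where N is above one, as reckoned for ash, the flow can pass the whole charge within the time, the dissolved amount follows the loading, and the first view has its region. Below one, as reckoned for maple and alder, the dissolved amount is F·t and loading drops out. The reckoning committed to here is therefore equal target in maple and alder, with less in ash, and not the doubling of the first view.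

The forecast reads 4.6 mM, 9.3 mM, 18.6 mM, rises all the way, on the ground: "If everything stays first order, target scales with loading".

The flask gives 3.13 mM, 3.98 mM, 4.07 mM: rises all the way.

    tight pair ⇌ loose pair (K = 1.60, k = 0.630 s⁻¹)
    reagent + tight pair → target (k = 2000 M⁻¹ s⁻¹)
    starting material ⇌ tight pair (K = 0.0370, k = 0.00260 s⁻¹)
    solid substrate ⇌ starting material, rate k4*(cs4 - [starting material]) while solid is left; crystals form when [starting material] > cs4 (solubility = 7.20 mM, k = 0.00250 s⁻¹)
    reagent + loose pair → isomer of the product A (k = 7600 M⁻¹ s⁻¹)
    target ⇌ isomer of the product B (K = 0.690, k = 0.00490 s⁻¹)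

Ash ended with its reagent, the limiting reagent there, at 0 % of its charge, and maple with 46.2 %. The flow 0.893 mM min⁻¹ over 15 min counts 13.4 mM dissolved in maple and in alder. At 15.0 min the solid substrate stands at 50.2 % in maple and 75.1 % in alder, which makes 9.96 mM dissolved in maple and 9.97 mM in alder.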